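**Retrosynthetic overview**

1. Locants used: oxolane O1, C2 (CH2), C3 (tertiary carbinol carrying the benzyl group), C4 (CH carrying CH2OH), C5 (CH carrying the aryl group). Endgame: the phenols are freed last from benzyl ethers (12 → 13), and the C4 CH2OH comes from a CH2–Bpin group (11 → 12).
2. Key disconnection C3–C4: the oxolane, the only ring made, is closed by 5-exo-trig addition of the samarium ketyl of the C3 ketone in acyclic keto ether 10 to its (E)-alkenylboronate. This one step makes the ring, the quaternary carbinol C3 and the C4 stereocentre.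
3. Enabling feature: C3 is a tertiary carbinol (a latent ketyl) joined through C2–O1–C5 to C4. Its OH is anti to the one-carbon branch on C4 (an anti 1,3-diol HO–C3–C4–CH2–OH) and cis to the C5 aryl group, which is the outcome expected when a metal ketyl adds to an alkene with one allylic stereocentre.
4. 10 is taken apart at O1–C2 (Williamson ether synthesis), at C3–CH2Ar (Weinreb amide plus benzylic Grignard reagent) and at the C=C bond (cross-metathesis with vinyl-Bpin). This leads back to (R)-allylic alcohol 4, made from O-benzylvanillin 1 by vinyl addition and lipase resolution.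

Key step: step 6

Assumption: 1 and 7 (the benzyl ethers of vanillin and of vanillyl chloride) are taken as purchasable building blocks.

**Step 1**
Reactants: 1 4-(benzyloxy)-3-methoxybenzaldehyde
Product: 3 rac-1-[4-(benzyloxy)-3-methoxyphenyl]prop-2-en-1-yl acetate, via bromomagnesium alkoxide 2 (not isolated)
Conditions: CH2=CHMgBr (1.2 equiv), THF, −78 to 0 °C; then Ac2O (1.5 equiv), 0 °C to rt
Reagents that add atoms: vinylmagnesium bromide, C=C[Mg]Br; acetic anhydride, CC(=O)OC(C)=O
Why: Grignard 1,2-addition to an aryl aldehyde followed by O-acylation of the magnesium alkoxide in the same flask should give the racemic allylic acetate, the carbinol centre being formed without control on purpose.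

**Step 2**
Reactants: 3 rac-1-[4-(benzyloxy)-3-methoxyphenyl]prop-2-en-1-yl acetate
Product: 4 (1R)-1-[4-(benzyloxy)-3-methoxyphenyl]prop-2-en-1-ol
Conditions: immobilised Candida antarctica lipase B, n-BuOH (3 equiv), MTBE, 30 °C, stopped near 45% conversion; chromatography
Reagents that add atoms: none
Why: Lipase-catalysed enantioselective alcoholysis (kinetic resolution) should, by the Kazlauskas rule with aryl as the large and vinyl as the medium group, cleave only the (R)-acetate, so the future C5 stereocentre is fixed as R by selection and the unreacted (S)-acetate is removed by chromatography.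

**Step 3**
Reactants: 4 (1R)-1-[4-(benzyloxy)-3-methoxyphenyl]prop-2-en-1-ol
Product: 6 2-{[(1R)-1-[4-(benzyloxy)-3-methoxyphenyl]prop-2-en-1-yl]oxy}-N-methoxy-N-methylacetamide, via sodium alkoxide 5 (not isolated)
Conditions: NaH (1.05 equiv), THF, 0 °C; then BrCH2C(O)N(OMe)Me (1.2 equiv), 0 °C to rt
Reagents that add atoms: 2-bromo-N-methoxy-N-methylacetamide, CON(C)C(=O)CBr
Why: Williamson ether synthesis of the alkoxide with a primary α-bromo amide should proceed by SN2 at the CH2Br carbon, so the benzylic C–O bond and its R configuration are not touched.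

**Step 4**
Reactants: 6 the Weinreb amide ether from step 3; 7 1-(benzyloxy)-4-(chloromethyl)-2-methoxybenzene
Product: 9 1-[4-(benzyloxy)-3-methoxyphenyl]-3-{[(1R)-1-[4-(benzyloxy)-3-methoxyphenyl]prop-2-en-1-yl]oxy}propan-2-one, via benzylic Grignard reagent 8 (not isolated)
Conditions: 7, activated Mg turnings, THF, 0 °C, slow addition; then 6, THF, −78 to 0 °C; aq. NH4Cl
Reagents that add atoms: none
Why: Weinreb ketone synthesis: the benzylic Grignard reagent adds only once because the chelated tetrahedral magnesium adduct survives until work-up, and no stereocentre is formed or put at risk.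

**Step 5**
Reactants: 9 the allyl ether ketone from step 4
Product: 10 1-[4-(benzyloxy)-3-methoxyphenyl]-3-{[(1R,2E)-1-[4-(benzyloxy)-3-methoxyphenyl]-3-(4,4,5,5-tetramethyl-1,3,2-dioxaborolan-2-yl)prop-2-en-1-yl]oxy}propan-2-one
Conditions: vinylboronic acid pinacol ester (3 equiv), second-generation Grubbs catalyst (H2IMes)(PCy3)Cl2Ru=CHPh (5 mol %), CH2Cl2, 40 °C
Reagents that add atoms: 4,4,5,5-tetramethyl-2-vinyl-1,3,2-dioxaborolane, C=CB1OC(C)(C)C(C)(C)O1
Why: Olefin cross-metathesis of a terminal alkene with vinyl pinacol boronate is a known route to (E)-alkenylboronates, and the ketone, the ethers and the allylic stereocentre should be inert to the ruthenium carbene.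

**Step 6**
Reactants: 10 the (E)-alkenylboronate keto ether from step 5
Product: 11 (3R,4S,5R)-5-[4-(benzyloxy)-3-methoxyphenyl]-3-[4-(benzyloxy)-3-methoxybenzyl]-4-[(4,4,5,5-tetramethyl-1,3,2-dioxaborolan-2-yl)methyl]oxolan-3-ol
Conditions: SmI2 (2.5 equiv, 0.1 M in THF, added over 1 h), HMPA (10 equiv), t-BuOH (3 equiv), THF (0.01 M in 10), −40 to 0 °C; then aq. NH4Cl
Reagents that add atoms: none
Why: Proposed new method: electron transfer from SmI2 to the ketone of 10 gives a samarium ketyl at C3 that adds to C4 of the (E)-alkenylboronate, whose vacant boron p orbital lowers the alkene LUMO and stabilises the radical formed at the exocyclic carbon, and a second electron transfer followed by protonation with t-BuOH gives the CH2–Bpin group. The closest known reaction type is the SmI2/HMPA ketyl–olefin cyclisation of δ,ε-unsaturated ketones onto unactivated alkenes and onto acrylate-type acceptors; an alkenylboronate as the acceptor is the new element. The oxolane is closed in the 5-exo-trig mode through a chair-like (Beckwith–Houk) transition state. C4 is controlled by the existing C5 centre, whose aryl group sits pseudo-equatorial and so ends up trans to the new CH2B branch, and C3 is controlled by the ketyl itself, whose bulky, negatively charged O–Sm(HMPA)n group turns away from the alkene so that oxygen ends up trans and the benzyl group cis to the CH2B branch, which is the (3R,4S,5R) array. The step needs ring closure to be faster than reductive cleavage of the α-alkoxy C2–O1 bond of the ketyl and than pinacol coupling, and this should be secured by the activated acceptor held five atoms away, by the (E) geometry that avoids allylic strain in the chair, and by slow addition of SmI2 at high dilution.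

**Step 7**
Reactants: 11 the cyclised boronate from step 6
Product: 12 (3R,4S,5R)-5-[4-(benzyloxy)-3-methoxyphenyl]-3-[4-(benzyloxy)-3-methoxybenzyl]-4-(hydroxymethyl)oxolan-3-ol
Conditions: 30% H2O2, 2 M NaOH, THF, 0 °C to rt
Reagents that add atoms: hydrogen peroxide, OO
Why: Oxidation of the primary alkyl pinacol boronate with basic hydrogen peroxide proceeds by 1,2-migration of carbon from boron to oxygen, which should turn CH2–B into CH2–OH without touching the three stereocentres.

**Step 8**
Reactants: 12 the dibenzyl ether from step 7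
Product: 13 (3R,4S,5R)-5-(4-hydroxy-3-methoxyphenyl)-3-(4-hydroxy-3-methoxybenzyl)-4-(hydroxymethyl)oxolan-3-ol (target)
Conditions: H2 (1 atm), 10% Pd/C, EtOAc–EtOH, rt, stopped at full debenzylation
Reagents that add atoms: none
Why: Catalytic hydrogenolysis of the two aryl benzyl ethers over palladium on carbon is expected to be much faster than cleavage of the benzylic C5–O1 bond of the oxolane, so the free bisphenol should be obtained with all stereocentres unchanged.

**Compound list**

1 | 4-(benzyloxy)-3-methoxybenzaldehyde | COc1cc(C=O)ccc1OCc1ccccc1 | starting material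
2 | bromomagnesium 1-[4-(benzyloxy)-3-methoxyphenyl]prop-2-en-1-olate (racemic) | C=CC(O[Mg]Br)c1ccc(OCc2ccccc2)c(OC)c1 | intermediate (not isolated)
3 | rac-1-[4-(benzyloxy)-3-methoxyphenyl]prop-2-en-1-yl acetate | C=CC(OC(C)=O)c1ccc(OCc2ccccc2)c(OC)c1 | intermediate
4 | (1R)-1-[4-(benzyloxy)-3-methoxyphenyl]prop-2-en-1-ol | C=C[C@@H](O)c1ccc(OCc2ccccc2)c(OC)c1 | intermediate
5 | sodium (1R)-1-[4-(benzyloxy)-3-methoxyphenyl]prop-2-en-1-olate | C=C[C@@H]([O-])c1ccc(OCc2ccccc2)c(OC)c1.[Na+] | intermediate (not isolated)
6 | 2-{[(1R)-1-[4-(benzyloxy)-3-methoxyphenyl]prop-2-en-1-yl]oxy}-N-methoxy-N-methylacetamide | CON(C)C(=O)CO[C@@H](c1ccc(OCc2ccccc2)c(OC)c1)C=C | intermediate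
7 | 1-(benzyloxy)-4-(chloromethyl)-2-methoxybenzene | COc1cc(CCl)ccc1OCc1ccccc1 | starting material
8 | [4-(benzyloxy)-3-methoxybenzyl]magnesium chloride | COc1cc(C[Mg]Cl)ccc1OCc1ccccc1 | intermediate (not isolated)
9 | 1-[4-(benzyloxy)-3-methoxyphenyl]-3-{[(1R)-1-[4-(benzyloxy)-3-methoxyphenyl]prop-2-en-1-yl]oxy}propan-2-one | COc1cc(CC(=O)CO[C@@H](c2ccc(OCc3ccccc3)c(OC)c2)C=C)ccc1OCc1ccccc1 | intermediate
10 | 1-[4-(benzyloxy)-3-methoxyphenyl]-3-{[(1R,2E)-1-[4-(benzyloxy)-3-methoxyphenyl]-3-(4,4,5,5-tetramethyl-1,3,2-dioxaborolan-2-yl)prop-2-en-1-yl]oxy}propan-2-one | COc1cc(CC(=O)CO[C@@H](c2ccc(OCc3ccccc3)c(OC)c2)/C=C/B4OC(C)(C)C(C)(C)O4)ccc1OCc1ccccc1 | intermediate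
11 | (3R,4S,5R)-5-[4-(benzyloxy)-3-methoxyphenyl]-3-[4-(benzyloxy)-3-methoxybenzyl]-4-[(4,4,5,5-tetramethyl-1,3,2-dioxaborolan-2-yl)methyl]oxolan-3-ol | COc1cc(C[C@]2(O)CO[C@@H](c3ccc(OCc4ccccc4)c(OC)c3)[C@@H]2CB5OC(C)(C)C(C)(C)O5)ccc1OCc1ccccc1 | intermediate
12 | (3R,4S,5R)-5-[4-(benzyloxy)-3-methoxyphenyl]-3-[4-(benzyloxy)-3-methoxybenzyl]-4-(hydroxymethyl)oxolan-3-ol | COc1cc(C[C@]2(O)CO[C@@H](c3ccc(OCc4ccccc4)c(OC)c3)[C@@H]2CO)ccc1OCc1ccccc1 | intermediate
13 | (3R,4S,5R)-5-(4-hydroxy-3-methoxyphenyl)-3-(4-hydroxy-3-methoxybenzyl)-4-(hydroxymethyl)oxolan-3-ol | COc1cc(C[C@]2(O)CO[C@@H](c3ccc(O)c(OC)c3)[C@@H]2CO)ccc1O | target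

**Step count**

Total: 8 steps. Longest linear sequence: 8 steps (1 → 3 → 4 → 6 → 9 → 10 → 11 → 12 → 13); Grignard reagent 8 is generated inside step 4.

**Steps most likely to fail**

Step 6 (proposed new method). The ketyl may expel the α-alkoxide (cleavage of C2–O1 and loss of the tether) or dimerise before it adds to the alkenylboronate, boron may bind the samarium alkoxide, or facial control at C3 may be poor. The fallback uses known chemistry throughout and avoids the ketyl: it sets out from 4 (through its alkoxide 5) and comes back to the route at 13. Williamson alkylation of 5 with propargyl bromide should give the (R)-allyl propargyl ether F1. Sonogashira coupling (Pd(PPh3)2Cl2, CuI, Et3N) with commercial 1-(benzyloxy)-4-bromo-2-methoxybenzene should give the aryl alkyne F2. Epoxidation of the terminal alkene with mCPBA/NaHCO3 should give the oxirane F3 as both epimers at the new oxirane carbon, which does not matter because that carbon becomes a radical. Cp2TiCl (trivalent titanium, from Cp2TiCl2 and Zn, THF) opens the oxirane to the secondary β-titanoxy radical at C4, which closes the same C3–C4 bond 5-exo-dig onto the aryl alkyne; this is the titanocene epoxide radical cyclisation used for furano lignans. It should give the 3-benzylidene oxolane F4 with the C4 hydroxymethyl group trans to the C5 aryl group. Dimethyldioxirane in acetone should epoxidise the exocyclic alkene from the face away from the adjacent C4 substituent to give the spiro-oxirane F5. Hydrogenolysis (H2, Pd/C) then cleaves the benzylic C–O bond of the oxirane, which leaves the C3–OH with the benzyl group, and both benzyl ethers, giving 13.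

Step 5. Cross-metathesis at the α-branched allylic ether may be slow or incomplete, with self-metathesis of the vinylboronate and alkene isomerisation as competing processes. The fallback changes the acceptor and sets out from 9, coming back to the route at 12. Cross-metathesis with methyl acrylate, one of the most reliable partners, should give the (E)-enoate F6. The well-precedented ketyl–enoate cyclisation (SmI2, MeOH, THF, −78 °C) should give the hydroxy ester F7 with the same anti sense; its CH2CO2Me group is trans to the C3–OH, so no lactone can form. LiOH should give the acid F8. The Barton ester F9 (N-hydroxypyridine-2-thione, DCC) is photolysed under O2 with t-BuSH to the hydroperoxide F10, and P(OMe)3 reduces this to 12; this decarboxylative hydroxylation removes the extra carbon.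

Step 8. Over-reduction may occur: once the phenols are free, the benzylic C5–O1 bond of the oxolane can be hydrogenolysed, which opens the ring. The fallback sets out from 12 and ends at 13 by a non-reductive, Lewis-acid debenzylation (BCl3, pentamethylbenzene as benzyl cation scavenger, CH2Cl2, −78 °C). It makes no new compound F0.

**Further compounds**

F1 | step 6 | 1-(benzyloxy)-2-methoxy-4-[(1R)-1-(prop-2-yn-1-yloxy)prop-2-en-1-yl]benzene | C#CCO[C@@H](c1ccc(OCc2ccccc2)c(OC)c1)C=C
F2 | step 6 | (R)-allyl ether carrying the 3-[4-(benzyloxy)-3-methoxyphenyl]prop-2-yn-1-yl group | COc1cc(C#CCO[C@@H](c2ccc(OCc3ccccc3)c(OC)c2)C=C)ccc1OCc1ccccc1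
F3 | step 6 | oxirane from F2 (benzylic centre unchanged in space, now labelled S; both oxirane epimers) | COc1cc(C#CCO[C@@H](c2ccc(OCc3ccccc3)c(OC)c2)C2CO2)ccc1OCc1ccccc1
F4 | step 6 | 3-benzylidene oxolane, C4 hydroxymethyl trans to C5 aryl (alkene geometry open) | COc1cc(C=C2CO[C@@H](c3ccc(OCc4ccccc4)c(OC)c3)[C@@H]2CO)ccc1OCc1ccccc1
F5 | step 6 | spiro-oxirane at C3, oxygen on the face of the C5 aryl group | COc1cc(C2O[C@]23CO[C@@H](c4ccc(OCc5ccccc5)c(OC)c4)[C@@H]3CO)ccc1OCc1ccccc1
F6 | step 5 | methyl (2E,4R)-4-[4-(benzyloxy)-3-methoxyphenyl]-4-{3-[4-(benzyloxy)-3-methoxyphenyl]-2-oxopropoxy}but-2-enoate | COc1cc(CC(=O)CO[C@@H](c2ccc(OCc3ccccc3)c(OC)c2)/C=C/C(=O)OC)ccc1OCc1ccccc1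
F7 | step 5 | methyl 2-[(3R,4S,5R)-3,5-disubstituted 3-hydroxyoxolan-4-yl]acetate (aryl groups as in 12) | COc1cc(C[C@]2(O)CO[C@@H](c3ccc(OCc4ccccc4)c(OC)c3)[C@@H]2CC(=O)OC)ccc1OCc1ccccc1
F8 | step 5 | the carboxylic acid of F7 | COc1cc(C[C@]2(O)CO[C@@H](c3ccc(OCc4ccccc4)c(OC)c3)[C@@H]2CC(=O)O)ccc1OCc1ccccc1
F9 | step 5 | Barton ester (2-thioxopyridin-1-yl ester) of F8 | COc1cc(C[C@]2(O)CO[C@@H](c3ccc(OCc4ccccc4)c(OC)c3)[C@@H]2CC(=O)ON5C=CC=CC5=S)ccc1OCc1ccccc1
F10 | step 5 | C4 hydroperoxymethyl analogue of 12 | COc1cc(C[C@]2(O)CO[C@@H](c3ccc(OCc4ccccc4)c(OC)c3)[C@@H]2COO)ccc1OCc1ccccc1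
F0 | step 8 | none | none
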